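**Retrosynthetic overview**
1. The target is reached last by hydrogenolysis of the O-benzyl ether of a tetra-oxygenated hydroquinone, followed by air oxidation of the resulting benzenetriol to the hydroxyquinone.
2. The six-membered ring is the only ring formed in the route. It arises by thermal ring expansion of a 4-alkenyl-4-hydroxycyclobutenone, in which a 6π closure makes the ring bond between the carbonyl carbon next to the ring CH and the oxygen-bearing carbon next to the docosyl carbon.
3. That cyclobutenone comes from 1,2-addition of a cis-β-benzyloxyvinyllithium (bringing the docosyl carbon and the oxygenated carbon) to methyl semisquarate (bringing the two carbonyl carbons, the CH and the methoxy carbon). The four-membered ring is bought as dimethyl squarate and consumed.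
4. The vinyllithium comes from a (Z)-2-bromo enol ether, made by Kumada coupling of docosylmagnesium bromide with a 2-bromovinyl benzyl ether followed by bromination and dehydrobromination.
5. Enabling feature: in the 1,2,4,5-tetraoxygenated six-membered ring, the C(=O)–CH=C(OMe)–C(=O) half is a ring-opened semisquarate, and the C(docosyl)=C(OH) half is an enol ether whose oxygenated carbon is nucleophilic toward the ketene carbon that becomes the neighbouring carbonyl.

Key step: step 6

Remark: the side chain is read as unbranched docosyl (C22H45). The target has no stereocentre, so only the double-bond geometry of intermediates has to be controlled.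

**Step 1**
Reactants: 1 dimethyl squarate (3,4-dimethoxycyclobut-3-ene-1,2-dione)
Product: 3 3-methoxycyclobut-3-ene-1,2-dione (methyl semisquarate), via hydride adduct 2 (not isolated)
Conditions: LiAlH(OtBu)3 (1.05 equiv), THF, −78 °C; then 6 M HCl, CH2Cl2, 0 °C to rt
Reagents that add atoms: water, O
Why: A bulky hydride adds once to one of the two equivalent squarate carbonyl carbons (1,2-reduction), and acid then ionises the allylic carbinol of 2 so that water adds at the distal methoxy-bearing carbon and methanol is lost (allylic transposition with vinylogous-ester hydrolysis, the standard conversion of squarate diesters into semisquarates).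

**Step 2**
Reactants: 4 benzyl vinyl ether
Product: 6 (Z)-1-(benzyloxy)-2-bromoethene, via dibromo ether 5 (not isolated)
Conditions: Br2 (1.0 equiv), CH2Cl2, −78 °C; then i-Pr2NEt, −78 °C to rt
Reagents that add atoms: bromine, BrBr
Why: Bromine adds to the enol ether to give the α,β-dibromo ether 5, whose labile α-bromide ionises to an oxocarbenium ion that the hindered amine deprotonates (bromination–dehydrobromination of a vinyl ether); the cis bromide is the expected major isomer, although either geometry serves in step 3.

**Step 3**
Reactants: 7 1-bromodocosane; 6 (Z)-1-(benzyloxy)-2-bromoethene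
Product: 9 (Z)-1-(benzyloxy)tetracos-1-ene, via docosylmagnesium bromide 8 (not isolated)
Conditions: Mg turnings, THF, 50 °C; then 6, NiCl2(dppp) (2 mol %; dppp = Ph2P(CH2)3PPh2), THF, 0 °C to rt
Reagents that add atoms: none
Why: Kumada–Tamao–Corriu coupling, in which nickel should insert into the alkenyl C–Br bond much faster than into the enol-ether C–O bond, the chelating diphosphine suppresses β-hydride elimination from the docosyl–nickel intermediate, and the alkene geometry is retained (it is erased in step 4 in any case).

**Step 4**
Reactants: 9 (Z)-1-(benzyloxy)tetracos-1-ene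
Product: 11 (Z)-1-(benzyloxy)-2-bromotetracos-1-ene, via dibromide 10 (not isolated)
Conditions: Br2 (1.0 equiv), CH2Cl2, −78 °C; then DBU, −78 °C to rt; chromatography on Et3N-deactivated silica
Reagents that add atoms: bromine, BrBr
Why: The same bromination–dehydrobromination applied to a 1,2-disubstituted enol ether, where ionisation of the α-bromo ether of 10 and loss of the proton at the bromine-bearing carbon should give the 2-bromo enol ether; the isomer with bromine cis to oxygen (Z) is separated from any (E)-isomer.

**Step 5**
Reactants: 11 (Z)-1-(benzyloxy)-2-bromotetracos-1-ene; 3 3-methoxycyclobut-3-ene-1,2-dione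
Product: 13 racemic 4-[(Z)-1-(benzyloxy)tetracos-1-en-2-yl]-4-hydroxy-3-methoxycyclobut-2-en-1-one, via vinyllithium 12 (not isolated)
Conditions: t-BuLi (2.0 equiv), THF/Et2O, −78 °C; cannulate into 3, THF, −78 °C; then H2O, −78 to 0 °C; crude product passed quickly through Et3N-deactivated silica
Reagents that add atoms: none
Why: Bromine–lithium exchange proceeds with retention to the cis-β-alkoxyvinyllithium 12, which is held by internal O–Li coordination and cannot undergo anti β-elimination, and 12 should add 1,2 to the more electrophilic carbonyl of 3 (the one attached to the methoxy-bearing carbon, not the vinylogous-ester carbonyl), as organolithium reagents do with 3-alkoxycyclobutenediones; the carbinol centre forms as a racemate and is destroyed in step 6.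

**Step 6**
Reactants: 13 racemic 4-[(Z)-1-(benzyloxy)tetracos-1-en-2-yl]-4-hydroxy-3-methoxycyclobut-2-en-1-one
Product: 16 2-(benzyloxy)-3-docosyl-5-methoxybenzene-1,4-diol, via dienylketene 14 (not isolated), via cyclohexadienone 15 (not isolated)
Conditions: degassed PhMe, 110 °C, argon; concentrate under argon, crude hydroquinone used directly in step 7
Reagents that add atoms: none
Why: At 110 °C the C1–C4 bond of cyclobutenone 13 should open in a conrotatory 4π-electrocyclic step to dienylketene 14, a disrotatory 6π-electrocyclisation then joins the ketene carbon (later the ring carbonyl carbon next to the ring CH) to the benzyloxy-bearing alkene terminus (later the hydroxyl-bearing carbon next to the docosyl carbon) to give dienone 15, and enolisation of 15 gives the aromatic hydroquinone 16, which is kept at this oxidation level because step 7 is carried out on the hydroquinone. The closest known reaction type is the Moore-type thermal ring expansion of 4-alkenyl-4-hydroxycyclobutenones to hydroquinones. The six-membered ring, the only ring closed, forms by 6π-electrocyclic closure between the two ends of the dienylketene, a thermally allowed pericyclic closure. No new stereocentre remains, since the sp3 carbon of 15 is lost on aromatisation and the carbinol centre of 13 is consumed in the ring opening. The step needs outward rotation of the hydroxyl group (so that the alkenyl arm lies cis to the ketene) and C–C closure in preference to capture of the ketene by the hydroxyl, and both are secured by the substrate: a 4-hydroxyl donor rotates outward by torquoselectivity, and the enol-ether terminus is a nucleophilic carbon matched to the electrophilic ketene carbon. The positions of all four ring substituents follow from the connectivity of 13 and cannot scramble.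

**Step 7**
Reactants: 16 2-(benzyloxy)-3-docosyl-5-methoxybenzene-1,4-diol
Product: 18 3-docosyl-2-hydroxy-5-methoxy-1,4-benzoquinone, via triol 17 (not isolated)
Conditions: H2 (1 atm), 10% Pd/C, THF/EtOAc, rt; filter through Celite; then air, rt
Reagents that add atoms: none
Why: Hydrogen over palladium should cleave the benzyl aryl ether of 16 while the methyl ether and the arene are inert, and the resulting 1,2,4-benzenetriol 17 is autoxidised by air to the 2-hydroxy-1,4-benzoquinone (standard O-debenzylation followed by aerobic oxidation of a hydroxyhydroquinone).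

**Compound list**
1 | dimethyl squarate (3,4-dimethoxycyclobut-3-ene-1,2-dione) | COC1=C(OC)C(=O)C1=O | starting material
2 | 4-hydroxy-2,3-dimethoxycyclobut-2-en-1-one (racemic) | COC1=C(OC)C(O)C1=O | intermediate
3 | 3-methoxycyclobut-3-ene-1,2-dione (methyl semisquarate) | COC1=CC(=O)C1=O | intermediate
4 | benzyl vinyl ether | C=COCc1ccccc1 | starting material
5 | (1,2-dibromoethoxy)methylbenzene (racemic) | BrCC(Br)OCc1ccccc1 | intermediate
6 | (Z)-1-(benzyloxy)-2-bromoethene | Br/C=C\OCc1ccccc1 | intermediate
7 | 1-bromodocosane | CCCCCCCCCCCCCCCCCCCCCCBr | starting material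
8 | docosylmagnesium bromide | CCCCCCCCCCCCCCCCCCCCCC[Mg]Br | intermediate
9 | (Z)-1-(benzyloxy)tetracos-1-ene | CCCCCCCCCCCCCCCCCCCCCC/C=C\OCc1ccccc1 | intermediate
10 | 1-(benzyloxy)-1,2-dibromotetracosane (mixture of diastereomers) | CCCCCCCCCCCCCCCCCCCCCCC(Br)C(Br)OCc1ccccc1 | intermediate
11 | (Z)-1-(benzyloxy)-2-bromotetracos-1-ene (bromine cis to oxygen) | CCCCCCCCCCCCCCCCCCCCCC/C(Br)=C/OCc1ccccc1 | intermediate
12 | [(E)-1-(benzyloxy)tetracos-1-en-2-yl]lithium (lithium cis to oxygen) | CCCCCCCCCCCCCCCCCCCCCC/C([Li])=C/OCc1ccccc1 | intermediate
13 | racemic 4-[(Z)-1-(benzyloxy)tetracos-1-en-2-yl]-4-hydroxy-3-methoxycyclobut-2-en-1-one | CCCCCCCCCCCCCCCCCCCCCC/C(=C/OCc1ccccc1)C1(O)C(=O)C=C1OC | intermediate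
14 | (3Z,5Z)-6-(benzyloxy)-5-docosyl-4-hydroxy-3-methoxyhexa-1,3,5-trien-1-one | O=C=C/C(OC)=C(O)\C(CCCCCCCCCCCCCCCCCCCCCC)=C/OCc1ccccc1 | intermediate
15 | 6-(benzyloxy)-5-docosyl-4-hydroxy-3-methoxycyclohexa-2,4-dien-1-one (racemic) | CCCCCCCCCCCCCCCCCCCCCCC1=C(O)C(OC)=CC(=O)C1OCc2ccccc2 | intermediate
16 | 2-(benzyloxy)-3-docosyl-5-methoxybenzene-1,4-diol | CCCCCCCCCCCCCCCCCCCCCCc1c(O)c(OC)cc(O)c1OCc2ccccc2 | intermediate
17 | 3-docosyl-5-methoxybenzene-1,2,4-triol | CCCCCCCCCCCCCCCCCCCCCCc1c(O)c(O)cc(OC)c1O | intermediate
18 | 3-docosyl-2-hydroxy-5-methoxy-1,4-benzoquinone | CCCCCCCCCCCCCCCCCCCCCCC1=C(O)C(=O)C=C(OC)C1=O | target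

**Step count and risks**
Total steps: 7. Longest linear sequence: 6 steps (4 → 6 → 9 → 11 → 13 → 16 → 18).

Steps most likely to fail:

1. Step 5. The vinyllithium may lose lithium benzyloxide by β-elimination or metalate its own benzylic position before it adds, and the enol-ether carbinol may undergo acid-triggered allylic transposition during work-up. The fallback sets out from 7 and comes back to the route at 18, avoiding any vinyl anion. Commercial 1,2,4,5-tetramethoxybenzene is lithiated between two methoxy groups (n-BuLi, THF, 0 °C) and alkylated with 7 to give 3-docosyl-1,2,4,5-tetramethoxybenzene F1. Oxidative demethylation with (NH4)2Ce(NO3)6 in MeCN/H2O should give 3-docosyl-2,5-dimethoxy-1,4-benzoquinone F2. Hydrolysis of both vinylogous esters (aq HClO4, dioxane) gives 3-docosyl-2,5-dihydroxy-1,4-benzoquinone F3. Acid-catalysed methylation (MeOH, cat. H2SO4, reflux) should then occur at the less hindered hydroxyl, remote from the docosyl chain, to give 18.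

2. Step 4. The dehydrobromination may show poor control of double-bond geometry, leaving much (E)-bromide whose lithio derivative fragments to the alkyne. The fallback sets out from 8 and comes back at 11, fixing the geometry by mechanism. Transmetalation of 8 with ZnBr2 gives docosylzinc bromide F4. Benzyl formate is converted by Ramirez dibromo-olefination (CBr4, PPh3, CH2Cl2) into benzyl 2,2-dibromovinyl ether F5. A Negishi mono-alkylation of F5 with F4, catalysed by PdCl2(DPEphos) (DPEphos = bis(2-diphenylphosphinophenyl) ether), should replace the bromide trans to the benzyloxy group first and leave bromine cis to oxygen, which is 11.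

3. Step 6. The hydroxyl may rotate inward or the closure may be slow, so that the ketene is captured by the hydroxyl as a butenolide, or the free tertiary allylic carbinol may ionise on heating. The fallback sets out from 13 and comes back at 16. Silylation (Me3SiCl, imidazole, CH2Cl2, or Me3SiCl quench of the lithium alkoxide of step 5) gives 4-[(Z)-1-(benzyloxy)tetracos-1-en-2-yl]-3-methoxy-4-(trimethylsilyloxy)cyclobut-2-en-1-one F6. Thermolysis in PhMe at 110 °C should give 2-(benzyloxy)-3-docosyl-5-methoxy-4-(trimethylsilyloxy)phenol F7, since the silyl ether cannot add to the ketene and cannot ionise as readily. Cleavage of the aryl silyl ether with dilute aqueous HCl in THF under argon then gives 16.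

**Further compounds**
F1 | step 5 | 3-docosyl-1,2,4,5-tetramethoxybenzene | CCCCCCCCCCCCCCCCCCCCCCc1c(OC)c(OC)cc(OC)c1OC
F2 | step 5 | 3-docosyl-2,5-dimethoxy-1,4-benzoquinone | CCCCCCCCCCCCCCCCCCCCCCC1=C(OC)C(=O)C=C(OC)C1=O
F3 | step 5 | 3-docosyl-2,5-dihydroxy-1,4-benzoquinone | CCCCCCCCCCCCCCCCCCCCCCC1=C(O)C(=O)C=C(O)C1=O
F4 | step 4 | docosylzinc bromide | CCCCCCCCCCCCCCCCCCCCCC[Zn]Br
F5 | step 4 | benzyl 2,2-dibromovinyl ether | BrC(Br)=COCc1ccccc1
F6 | step 6 | 4-[(Z)-1-(benzyloxy)tetracos-1-en-2-yl]-3-methoxy-4-(trimethylsilyloxy)cyclobut-2-en-1-one (racemic) | CCCCCCCCCCCCCCCCCCCCCC/C(=C/OCc1ccccc1)C1(O[Si](C)(C)C)C(=O)C=C1OC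
F7 | step 6 | 2-(benzyloxy)-3-docosyl-5-methoxy-4-(trimethylsilyloxy)phenol | CCCCCCCCCCCCCCCCCCCCCCc1c(O[Si](C)(C)C)c(OC)cc(O)c1OCc2ccccc2
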